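## The problem

Target 21 is a 1-aryl-1,2-dihydronaphthalene. Ring A (C4a, C5–C8, C8a) carries H at C5, OMe at C6, OH at C7 and OMe at C8. It is fused to ring B (C1, C2, C3, C4, C4a, C8a), in which C1 bears a 4-hydroxy-3,5-dimethoxyphenyl group, C2 and C3 each bear a methyl group, and C3=C4 is a styrene-type double bond. Both aryl units show the same 3,5-dimethoxy-4-hydroxy pattern, so one phenolic aldehyde can supply both. The bond that joins them, C1–C8a, ends at a ring carbon flanked by the C8 methoxy group and by C4a, and is the most crowded bond of the skeleton. C1 (S, doubly benzylic) and C2 (S, allylic) are adjacent, with the aryl and the methyl group cis. Neither centre lies next to a carbonyl group in 21, so neither can be corrected by equilibration. C1 therefore has to be set first by a catalyst, and C2 afterwards under the combined control of a catalyst and C1. The dihydronaphthalene can lose hydrogen from C1/C2 to give a naphthalene or shift its double bond under acid, base or metal hydrides, and the electron-rich phenols oxidise easily. The phenol protecting groups must therefore leave without hydrogenolysis and without strong acid or base. The feature that opens the key step is that C4 sits on C4a, ortho to C8a, which holds C1, while C2 is a methyl-bearing methine. A formyl group on C4a and an isopropenyl group on C1 thus map onto C4, C3 (terminal alkene carbon) and C2 (internal alkene carbon). Adding the aldehyde C–H across that alkene forms C3–C4 and C2–H in the ring-closing event and leaves a C4 ketone from which the C3 methyl and the C3=C4 bond follow.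

## Retrosynthesis

**21 from 20 (O–Si bonds).** The two phenols are unmasked last. Triisopropylsilyl (TIPS) ethers are chosen because they withstand aryllithium reagents, methoxide, amide bases and warm amine/formate, and leave with buffered fluoride, which touches neither the alkene nor C1–H. Benzyl ethers are excluded by the alkene, and acid-labile groups by the acid-sensitive styrene.

**20 from tetralone 15 through 19 and 17 (C4–H in place of C4–O, and C3–CH3).** The C3=C4 bond is traced to a C4 ketone. Enolisation of 15 can only occur towards C3, since C4a is aromatic, so methylation gives 17 and triflation gives 19 without any regiochemical question. Reduction of the enol triflate then puts hydrogen on C4. A reduction–dehydration sequence from 17 is equally short but passes through a C4 cation; it is kept as a reserve. The C3 centre of 17 is of no consequence because it becomes sp2. The forward steps must stop at monomethylation and must not move the new double bond.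

**15 from aldehyde 14 (C3–C4 and C2–H; key step).** Cutting C3–C4 and the C2–H bond opens ring B to a 2-(1-aryl-2-methylallyl)benzaldehyde. Against the neighbouring cuts (C1–C2, C2–C3, C4–C4a) this one has three advantages: it needs no pre-formed C2 centre, it uses the formyl group that ring A inherits from its starting aldehyde, and it closes the ring and creates C2 in one catalytic, atom-economical event. The precursor 14 has a single stereocentre. The forward reaction must be endo-selective and must place the C2 methyl cis to the C1 aryl group.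

**14 from boronic ester 10 through acetal 13 (C1–C2).** The isopropenyl group is attached to C1 by a stereoretentive alkenylation of a secondary dibenzylic boronic ester, followed by release of the aldehyde. A direct enantioselective transfer of a branched alkenyl group to the quinone methide 8 would save one operation. However, enantioselective copper-catalysed borylation of this acceptor class and stereoretentive alkenylation of secondary benzylic boronic esters are both established reaction types, so the boron relay is preferred. The step requires a boronate complex to form at a crowded boron atom and to rearrange with retention at C1.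

**10 from quinone methide 8 (C1–B).** C1 becomes stereogenic when a boryl group adds to the exocyclic carbon of the para-quinone methide 8. The quinone ring is symmetric, so the geometry of the exocyclic double bond does not matter, and aromatisation drives the addition. The precursor is flat and achiral. The catalyst must distinguish the two faces of a methide carbon that carries a di-ortho-substituted aryl group.

**8 from carbinol 7, and 7 from bromide 4 and syringaldehyde 1 (C1–C8a).** The crowded biaryl-methine bond is made early, by adding the ring A aryllithium 5 to the formyl group of 1. The carbinol 7 loses water towards the pendant ring, whose phenol is para to the carbinol; the ring A oxygen at C7 is meta and cannot compete. The ring A formyl group has to be masked as an acetal for this step, and the pendant phenol has to stay free so that 8 can form.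

**4 from 1 through 3 and 2.** Ring A is 1 itself after bromination at the only open position type, silylation and acetal formation. The bromine marks C8a and the formyl carbon becomes C4.

## Roads not taken

**Alternative 1:** conjunctive coupling across a styrenyl boronate.
- **Cut and key step:** C1–C8a and C2–CH3 are cut together. The methyl boronate complex of the styrenyl pinacol boronate A1 would be coupled with the ring A aryl triflate A2 under a palladium catalyst with a chiral ferrocenyl bisphosphine. The aryl group adds to C1 while methyl migrates from boron to C2, giving the 1,1-diaryl-2-borylpropane A3.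
- **Merits:** one catalytic event joins the two rings and sets both stereocentres, with the relative configuration fixed by the alkene geometry and the absolute configuration by the ligand. In this respect it is better than the chosen plan, which needs two separate stereodefining steps.
- **Weak points:** the addition is anti across the alkene. A3 with the C1/C2 relationship that leads to cis-21 therefore derives from the Z-boronate (A1 as drawn); the readily made E isomer would lead to the trans series. β-Aryl alkenyl boronates are far less reactive in this coupling than vinyl boronates. A2 has both ortho positions occupied and needs a phenol at C8a, which syringaldehyde 1 does not offer. After A3 the C2–B bond still has to be extended to C3 with its methyl group and ring B closed onto C4.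
- **Comparison:** the chosen plan gives up the one-step setting of two centres. In return it uses a ring closure with close precedent and building blocks that come directly from 1.

**Alternative 2:** ene-type cyclisation of a quinone methide.
- **Cut and key step:** C1–C2 is cut. A chiral Brønsted acid would activate the quinone methide A4, whose ring A carries an (E)-2-methylbut-2-enyl chain at C4a. The alkene attacks C1 through C2, and the C3 cation loses the C4 proton to give A5, the ring A silyl ether of 21.
- **Merits:** this is the shortest road by a wide margin. Ring B, both stereocentres and the C3=C4 bond arise in one step at the final oxidation level. If the selectivity could be secured it would be the better synthesis.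
- **Weak points:** the nucleophile is an unactivated trisubstituted alkene that cannot bind to the catalyst, so both enantio- and diastereocontrol lack close precedent. Proton loss can also occur from the C3 methyl group or from C2. The acid-sensitive styrene is formed under the acid that makes it.
- **Comparison:** the chosen plan costs about six more steps. Each of its stereochemical events has a known counterpart and can be checked on its own, C1 at 10 and C2 at 15.

**Alternative 3:** invertive enolate alkylation.
- **Cut and key step:** C2–C3 is cut. The potassium enolate of the ring A propiophenone A6 would displace the C2 tosylate with inversion in a 6-exo-tet closure, giving the 2,3-dimethyl-1-tetralone A7.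
- **Merits:** the C3 methyl group arrives with the nucleophile, so the methylation step of the chosen plan is saved. The closure is stereospecific, and A7 has the same endgame as 17.
- **Weak points:** the tosylate is secondary and sits next to a diarylmethine. Substitution is slow there, elimination and participation of the electron-rich aryl groups compete, and O-alkylation is possible. A6 needs both C1 and C2 in place before the ring is closed, which lengthens the open-chain part.
- **Comparison:** the chosen plan needs one more step after ring closure. It makes C2 from a flat alkene carbon in the closure itself and needs only one pre-set centre.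

Key step: step 9

Remark on the chemistry: atom numbers C1–C8a are those of ring A and ring B of the target; the antipodes of the chiral ligands in steps 6 and 9 are fixed on the first run, and the configurations written are the ones required.

Step 1
Reactants: 1 syringaldehyde (4-hydroxy-3,5-dimethoxybenzaldehyde)
Product: 2 2-bromo-4-hydroxy-3,5-dimethoxybenzaldehyde
Conditions: Br2 (1.05 equiv), NaOAc, AcOH, rt
Reagents that add atoms: bromine, BrBr
Why: Electrophilic aromatic bromination; the two open positions are equivalent and each is ortho to one methoxy group and para to the other, the formyl group slows a second bromination, and acetate takes up HBr.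

Step 2
Reactants: 2 2-bromo-4-hydroxy-3,5-dimethoxybenzaldehyde
Product: 3 2-bromo-3,5-dimethoxy-4-(triisopropylsilyloxy)benzaldehyde
Conditions: i-Pr3SiCl, imidazole, DMF, 40 °C
Reagents that add atoms: chlorotriisopropylsilane, CC(C)[Si](Cl)(C(C)C)C(C)C
Why: Imidazole-promoted silylation of a phenol; the TIPS ether is chosen because it must later survive aryllithium, methoxide, amide bases and warm amine/formate.

Step 3
Reactants: 3 2-bromo-3,5-dimethoxy-4-(triisopropylsilyloxy)benzaldehyde
Product: 4 2-[2-bromo-3,5-dimethoxy-4-(triisopropylsilyloxy)phenyl]-1,3-dioxolane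
Conditions: HOCH2CH2OH, TsOH·H2O (cat.), toluene, reflux, Dean–Stark
Reagents that add atoms: ethane-1,2-diol, OCCO
Why: Acid-catalysed acetal formation driven by azeotropic removal of water; it masks the future C4 formyl group for the lithiation, and the aryl TIPS ether tolerates catalytic sulfonic acid.

Step 4
Reactants: 4 2-[2-bromo-3,5-dimethoxy-4-(triisopropylsilyloxy)phenyl]-1,3-dioxolane; 1 syringaldehyde
Product: 7 racemic [6-(1,3-dioxolan-2-yl)-2,4-dimethoxy-3-(triisopropylsilyloxy)phenyl](4-hydroxy-3,5-dimethoxyphenyl)methanol, via aryllithium 5 (not isolated), via sodium phenolate 6 (not isolated)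
Conditions: 4, n-BuLi, THF, –78 °C; 1, NaH, THF, 0 °C (second flask); combine, –78 → 0 °C; aq. NH4Cl
Reagents that add atoms: none
Why: Bromine–lithium exchange followed by 1,2-addition of the aryllithium to the aldehyde forms C1–C8a; the phenol of 1 is held as its phenolate so that one equivalent of 5 suffices, and the carbinol centre is racemic because it is erased in step 5.

Step 5
Reactants: 7 racemic [6-(1,3-dioxolan-2-yl)-2,4-dimethoxy-3-(triisopropylsilyloxy)phenyl](4-hydroxy-3,5-dimethoxyphenyl)methanol
Product: 8 4-{[6-(1,3-dioxolan-2-yl)-2,4-dimethoxy-3-(triisopropylsilyloxy)phenyl]methylidene}-2,6-dimethoxycyclohexa-2,5-dien-1-one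
Conditions: PPTS (5 mol%), 4 Å MS, CH2Cl2, rt
Reagents that add atoms: none
Why: Acid-catalysed dehydration of a 4-hydroxybenzhydrol to a para-quinone methide; the benzhydryl cation is stabilised by both electron-rich rings so a weak acid suffices, and the sieves remove water and keep the dioxolane intact.

Step 6
Reactants: 8 4-{[6-(1,3-dioxolan-2-yl)-2,4-dimethoxy-3-(triisopropylsilyloxy)phenyl]methylidene}-2,6-dimethoxycyclohexa-2,5-dien-1-one
Product: 10 2-{(S)-[6-(1,3-dioxolan-2-yl)-2,4-dimethoxy-3-(triisopropylsilyloxy)phenyl][3,5-dimethoxy-4-(triisopropylsilyloxy)phenyl]methyl}-4,4,5,5-tetramethyl-1,3,2-dioxaborolane, via phenol boronate 9 (not isolated)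
Conditions: CuCl (5 mol%), Josiphos-type ferrocenyl bisphosphine (6 mol%, antipode that gives S), NaOt-Bu (10 mol%), B2pin2, MeOH, THF, rt; concentrate; i-Pr3SiCl, imidazole, DMF, 40 °C
Reagents that add atoms: bis(pinacolato)diboron, CC1(C)OB(OC1(C)C)B1OC(C)(C)C(C)(C)O1; chlorotriisopropylsilane, CC(C)[Si](Cl)(C(C)C)C(C)C
Why: Copper-catalysed enantioselective 1,6-conjugate borylation of a para-quinone methide; a phosphine-bound boryl complex of monovalent copper delivers boron to the exocyclic carbon, the chiral bisphosphine selects the face and so sets C1, and aromatisation drives the addition; the sensitive phenol 9 is silylated in the same flask.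

Step 7
Reactants: 10 2-{(S)-[6-(1,3-dioxolan-2-yl)-2,4-dimethoxy-3-(triisopropylsilyloxy)phenyl][3,5-dimethoxy-4-(triisopropylsilyloxy)phenyl]methyl}-4,4,5,5-tetramethyl-1,3,2-dioxaborolane
Product: 13 2-{2-[(1S)-1-[3,5-dimethoxy-4-(triisopropylsilyloxy)phenyl]-2-methylprop-2-en-1-yl]-3,5-dimethoxy-4-(triisopropylsilyloxy)phenyl}-1,3-dioxolane, via boronate complex 11 (not isolated), via iodo boronic ester 12 (not isolated)
Conditions: CH2=C(CH3)Br, t-BuLi, THF, –78 °C; add 10, –78 → 0 °C; I2, THF/MeOH, –78 °C; NaOMe, MeOH, –78 °C → rt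
Reagents that add atoms: 2-bromopropene (as isopropenyllithium), CC(Br)=C
Why: Zweifel olefination; isopropenyllithium forms the boronate complex, iodine triggers the 1,2-shift of the dibenzylic carbon from boron to the alkenyl carbon with retention at C1, and methoxide induces anti elimination of boron and iodine, so C1–B becomes C1–C2 with the configuration of 10.

Step 8
Reactants: 13 2-{2-[(1S)-1-[3,5-dimethoxy-4-(triisopropylsilyloxy)phenyl]-2-methylprop-2-en-1-yl]-3,5-dimethoxy-4-(triisopropylsilyloxy)phenyl}-1,3-dioxolane
Product: 14 2-[(1S)-1-[3,5-dimethoxy-4-(triisopropylsilyloxy)phenyl]-2-methylprop-2-en-1-yl]-3,5-dimethoxy-4-(triisopropylsilyloxy)benzaldehyde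
Conditions: PPTS, acetone/H2O, 50 °C
Reagents that add atoms: water, O
Why: Mild acid hydrolysis of the dioxolane, accelerated by the para silyloxy group; the acid is too weak to move the isopropenyl double bond or to start a carbonyl-ene reaction.

Step 9
Reactants: 14 2-[(1S)-1-[3,5-dimethoxy-4-(triisopropylsilyloxy)phenyl]-2-methylprop-2-en-1-yl]-3,5-dimethoxy-4-(triisopropylsilyloxy)benzaldehyde
Product: 15 (3R,4S)-4-[3,5-dimethoxy-4-(triisopropylsilyloxy)phenyl]-5,7-dimethoxy-3-methyl-6-(triisopropylsilyloxy)-3,4-dihydronaphthalen-1(2H)-one (3,4-cis)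
Conditions: [Rh(cod)Cl]2 (2.5 mol%), DTBM-SEGPHOS (matched antipode, 5.5 mol%), Na[B(3,5-(CF3)2C6H3)4] (6 mol%), 1,4-dioxane, 60 °C
Reagents that add atoms: none
Why: Intramolecular alkene hydroacylation catalysed by a cationic bisphosphine complex of monovalent rhodium; the closest known reaction type is the enantioselective 6-endo hydroacylation of ortho-allylbenzaldehydes with a 2-substituted allyl group, which gives 3-substituted 3,4-dihydronaphthalen-1(2H)-ones. Rhodium adds oxidatively into the formyl C4–H bond to give an acyl hydride of trivalent rhodium that the isopropenyl group holds as a chelate. The alkene inserts into Rh–H with hydrogen going to the internal carbon C2 and rhodium to the terminal carbon C3, and reductive elimination from the seven-membered acyl alkyl rhodacycle forms C3–C4. Ring B therefore closes in the 6-endo mode with respect to the alkene. The new centre C2 is fixed in the hydride insertion: the bulky bisphosphine selects the alkene face, and the substrate should reinforce it, because the C8 methoxy group forces the C1 aryl group out of the ring A plane, so hydride arrives anti to that aryl group and the C2 methyl ends up cis to it. Three selectivities are needed: endo over exo closure, secured by the 1,1-disubstituted alkene, which keeps rhodium off the tertiary carbon; hydroacylation over decarbonylation, secured by the short ortho tether that keeps the alkene bound; and cis over trans, secured by the matched ligand antipode together with the C1 centre. C1 is not involved and keeps its configuration.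

Step 10
Reactants: 15 (3R,4S)-4-[3,5-dimethoxy-4-(triisopropylsilyloxy)phenyl]-5,7-dimethoxy-3-methyl-6-(triisopropylsilyloxy)-3,4-dihydronaphthalen-1(2H)-one
Product: 17 (3S,4S)-4-[3,5-dimethoxy-4-(triisopropylsilyloxy)phenyl]-5,7-dimethoxy-2,3-dimethyl-6-(triisopropylsilyloxy)-3,4-dihydronaphthalen-1(2H)-one (mixture of C2 epimers), via lithium enolate 16 (not isolated)
Conditions: LiN(i-Pr)2 (1.05 equiv), THF, –78 °C; MeI, –78 → –20 °C
Reagents that add atoms: iodomethane, CI
Why: Enolate alkylation; the ketone can enolise only towards C3 of the target numbering, the lithium enolate is methylated on carbon, and the new centre need not be controlled because it becomes sp2 in step 11; the descriptor of the neighbouring methyl carbon changes from R to S only through the priority rules.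

Step 11
Reactants: 17 (3S,4S)-4-[3,5-dimethoxy-4-(triisopropylsilyloxy)phenyl]-5,7-dimethoxy-2,3-dimethyl-6-(triisopropylsilyloxy)-3,4-dihydronaphthalen-1(2H)-one
Product: 19 (3S,4S)-4-[3,5-dimethoxy-4-(triisopropylsilyloxy)phenyl]-5,7-dimethoxy-2,3-dimethyl-6-(triisopropylsilyloxy)-3,4-dihydronaphthalen-1-yl trifluoromethanesulfonate, via potassium enolate 18 (not isolated)
Conditions: KN(SiMe3)2, THF, –78 °C; PhNTf2, –78 → 0 °C; aq. NH4Cl
Reagents that add atoms: N-phenylbis(trifluoromethanesulfonimide), O=S(=O)(N(c1ccccc1)S(=O)(=O)C(F)(F)F)C(F)(F)F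
Why: Enol triflate formation by O-sulfonylation of the potassium enolate; only one enolate is possible, so the C3=C4 double bond of the target is placed without ambiguity.

Step 12
Reactants: 19 (3S,4S)-4-[3,5-dimethoxy-4-(triisopropylsilyloxy)phenyl]-5,7-dimethoxy-2,3-dimethyl-6-(triisopropylsilyloxy)-3,4-dihydronaphthalen-1-yl trifluoromethanesulfonate
Product: 20 (1S,2S)-1-[3,5-dimethoxy-4-(triisopropylsilyloxy)phenyl]-6,8-dimethoxy-2,3-dimethyl-7-(triisopropylsilyloxy)-1,2-dihydronaphthalene
Conditions: Pd(OAc)2 (5 mol%), PPh3 (10 mol%), Et3N, HCO2H, DMF, 60 °C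
Reagents that add atoms: none
Why: Palladium-catalysed formate reduction of an enol triflate; oxidative addition to zerovalent palladium, exchange of triflate for formate, loss of CO2 to a palladium hydride and reductive elimination replace C4–O by C4–H without touching C1 or C2.

Step 13
Reactants: 20 (1S,2S)-1-[3,5-dimethoxy-4-(triisopropylsilyloxy)phenyl]-6,8-dimethoxy-2,3-dimethyl-7-(triisopropylsilyloxy)-1,2-dihydronaphthalene
Product: 21 (7S,8S)-8-(4-hydroxy-3,5-dimethoxyphenyl)-1,3-dimethoxy-6,7-dimethyl-7,8-dihydronaphthalen-2-ol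
Conditions: Bu4NF, AcOH, THF, 0 °C
Reagents that add atoms: none
Why: Fluoride cleavage of the two aryl silyl ethers; acetic acid keeps the phenols protonated so that neither base-induced double-bond migration nor air oxidation of phenolates can set in.

## Compound list

1 | syringaldehyde (4-hydroxy-3,5-dimethoxybenzaldehyde) | COc1cc(C=O)cc(OC)c1O | starting material
2 | 2-bromo-4-hydroxy-3,5-dimethoxybenzaldehyde | COc1cc(C=O)c(Br)c(OC)c1O | intermediate
3 | 2-bromo-3,5-dimethoxy-4-(triisopropylsilyloxy)benzaldehyde | COc1cc(C=O)c(Br)c(OC)c1O[Si](C(C)C)(C(C)C)C(C)C | intermediate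
4 | 2-[2-bromo-3,5-dimethoxy-4-(triisopropylsilyloxy)phenyl]-1,3-dioxolane | COc1cc(C2OCCO2)c(Br)c(OC)c1O[Si](C(C)C)(C(C)C)C(C)C | intermediate
5 | [6-(1,3-dioxolan-2-yl)-2,4-dimethoxy-3-(triisopropylsilyloxy)phenyl]lithium | COc1cc(C2OCCO2)c([Li])c(OC)c1O[Si](C(C)C)(C(C)C)C(C)C | intermediate (not isolated)
6 | sodium 4-formyl-2,6-dimethoxyphenolate | [Na+].COc1cc(C=O)cc(OC)c1[O-] | intermediate (not isolated)
7 | racemic [6-(1,3-dioxolan-2-yl)-2,4-dimethoxy-3-(triisopropylsilyloxy)phenyl](4-hydroxy-3,5-dimethoxyphenyl)methanol | COc1cc(cc(OC)c1O)C(O)c1c(C2OCCO2)cc(OC)c(O[Si](C(C)C)(C(C)C)C(C)C)c1OC | intermediate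
8 | 4-{[6-(1,3-dioxolan-2-yl)-2,4-dimethoxy-3-(triisopropylsilyloxy)phenyl]methylidene}-2,6-dimethoxycyclohexa-2,5-dien-1-one | COC1=CC(=Cc2c(C3OCCO3)cc(OC)c(O[Si](C(C)C)(C(C)C)C(C)C)c2OC)C=C(OC)C1=O | intermediate
9 | 4-{(S)-[6-(1,3-dioxolan-2-yl)-2,4-dimethoxy-3-(triisopropylsilyloxy)phenyl](4,4,5,5-tetramethyl-1,3,2-dioxaborolan-2-yl)methyl}-2,6-dimethoxyphenol | COc1cc(cc(OC)c1O)[C@@H](c1c(C2OCCO2)cc(OC)c(O[Si](C(C)C)(C(C)C)C(C)C)c1OC)B1OC(C)(C)C(C)(C)O1 | intermediate (not isolated)
10 | 2-{(S)-[6-(1,3-dioxolan-2-yl)-2,4-dimethoxy-3-(triisopropylsilyloxy)phenyl][3,5-dimethoxy-4-(triisopropylsilyloxy)phenyl]methyl}-4,4,5,5-tetramethyl-1,3,2-dioxaborolane | COc1cc(cc(OC)c1O[Si](C(C)C)(C(C)C)C(C)C)[C@@H](c1c(C2OCCO2)cc(OC)c(O[Si](C(C)C)(C(C)C)C(C)C)c1OC)B1OC(C)(C)C(C)(C)O1 | intermediate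
11 | lithium {(S)-[6-(1,3-dioxolan-2-yl)-2,4-dimethoxy-3-(triisopropylsilyloxy)phenyl][3,5-dimethoxy-4-(triisopropylsilyloxy)phenyl]methyl}(prop-1-en-2-yl)(pinacolato)borate | [Li+].CC(=C)[B-]1(OC(C)(C)C(C)(C)O1)[C@@H](c1cc(OC)c(O[Si](C(C)C)(C(C)C)C(C)C)c(OC)c1)c1c(C2OCCO2)cc(OC)c(O[Si](C(C)C)(C(C)C)C(C)C)c1OC | intermediate (not isolated)
12 | 2-{(1S)-1-[6-(1,3-dioxolan-2-yl)-2,4-dimethoxy-3-(triisopropylsilyloxy)phenyl]-1-[3,5-dimethoxy-4-(triisopropylsilyloxy)phenyl]-3-iodo-2-methylpropan-2-yl}-4,4,5,5-tetramethyl-1,3,2-dioxaborolane (C2 epimers) | CC(CI)(B1OC(C)(C)C(C)(C)O1)[C@@H](c1cc(OC)c(O[Si](C(C)C)(C(C)C)C(C)C)c(OC)c1)c1c(C2OCCO2)cc(OC)c(O[Si](C(C)C)(C(C)C)C(C)C)c1OC | intermediate (not isolated)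
13 | 2-{2-[(1S)-1-[3,5-dimethoxy-4-(triisopropylsilyloxy)phenyl]-2-methylprop-2-en-1-yl]-3,5-dimethoxy-4-(triisopropylsilyloxy)phenyl}-1,3-dioxolane | COc1cc(cc(OC)c1O[Si](C(C)C)(C(C)C)C(C)C)[C@@H](c1c(C2OCCO2)cc(OC)c(O[Si](C(C)C)(C(C)C)C(C)C)c1OC)C(C)=C | intermediate
14 | 2-[(1S)-1-[3,5-dimethoxy-4-(triisopropylsilyloxy)phenyl]-2-methylprop-2-en-1-yl]-3,5-dimethoxy-4-(triisopropylsilyloxy)benzaldehyde | COc1cc(cc(OC)c1O[Si](C(C)C)(C(C)C)C(C)C)[C@@H](c1c(C=O)cc(OC)c(O[Si](C(C)C)(C(C)C)C(C)C)c1OC)C(C)=C | intermediate
15 | (3R,4S)-4-[3,5-dimethoxy-4-(triisopropylsilyloxy)phenyl]-5,7-dimethoxy-3-methyl-6-(triisopropylsilyloxy)-3,4-dihydronaphthalen-1(2H)-one | COc1cc([C@H]2c3c(cc(OC)c(O[Si](C(C)C)(C(C)C)C(C)C)c3OC)C(=O)C[C@H]2C)cc(OC)c1O[Si](C(C)C)(C(C)C)C(C)C | intermediate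
16 | lithium enolate of 15 (lithium 3,4-dihydronaphthalen-1-olate) | COc1cc([C@H]2c3c(cc(OC)c(O[Si](C(C)C)(C(C)C)C(C)C)c3OC)C(O[Li])=C[C@H]2C)cc(OC)c1O[Si](C(C)C)(C(C)C)C(C)C | intermediate (not isolated)
17 | (3S,4S)-4-[3,5-dimethoxy-4-(triisopropylsilyloxy)phenyl]-5,7-dimethoxy-2,3-dimethyl-6-(triisopropylsilyloxy)-3,4-dihydronaphthalen-1(2H)-one (C2 epimers) | COc1cc([C@H]2c3c(cc(OC)c(O[Si](C(C)C)(C(C)C)C(C)C)c3OC)C(=O)C(C)[C@H]2C)cc(OC)c1O[Si](C(C)C)(C(C)C)C(C)C | intermediate
18 | potassium enolate of 17 (potassium 2-methyl-3,4-dihydronaphthalen-1-olate) | COc1cc([C@H]2c3c(cc(OC)c(O[Si](C(C)C)(C(C)C)C(C)C)c3OC)C(O[K])=C(C)[C@H]2C)cc(OC)c1O[Si](C(C)C)(C(C)C)C(C)C | intermediate (not isolated)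
19 | (3S,4S)-4-[3,5-dimethoxy-4-(triisopropylsilyloxy)phenyl]-5,7-dimethoxy-2,3-dimethyl-6-(triisopropylsilyloxy)-3,4-dihydronaphthalen-1-yl trifluoromethanesulfonate | COc1cc([C@H]2c3c(cc(OC)c(O[Si](C(C)C)(C(C)C)C(C)C)c3OC)C(OS(=O)(=O)C(F)(F)F)=C(C)[C@H]2C)cc(OC)c1O[Si](C(C)C)(C(C)C)C(C)C | intermediate
20 | (1S,2S)-1-[3,5-dimethoxy-4-(triisopropylsilyloxy)phenyl]-6,8-dimethoxy-2,3-dimethyl-7-(triisopropylsilyloxy)-1,2-dihydronaphthalene | COc1cc([C@H]2c3c(cc(OC)c(O[Si](C(C)C)(C(C)C)C(C)C)c3OC)C=C(C)[C@H]2C)cc(OC)c1O[Si](C(C)C)(C(C)C)C(C)C | intermediate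
21 | (7S,8S)-8-(4-hydroxy-3,5-dimethoxyphenyl)-1,3-dimethoxy-6,7-dimethyl-7,8-dihydronaphthalen-2-ol | COc1cc([C@H]2c3c(cc(OC)c(O)c3OC)C=C(C)[C@H]2C)cc(OC)c1O | target

## Step count and least certain steps

Total: 13 steps. Longest linear sequence: 13 steps (1 to 21); syringaldehyde 1 enters a second time in step 4 without prior steps.

**Step 9 (key step).**
- What may go wrong: facial control in the hydride insertion may be weak or mismatched, which would give the trans isomer. A rhodium hydride may move the isopropenyl double bond into conjugation with the two aryl groups, which destroys C1. Decarbonylation of the acyl rhodium species may compete because the alkene is crowded.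
- Fallback: it sets out from 14. Me2AlCl in CH2Cl2 at low temperature promotes an intramolecular carbonyl-ene reaction that forms C3–C4 and gives (4S)-4-[3,5-dimethoxy-4-(triisopropylsilyloxy)phenyl]-5,7-dimethoxy-3-methylidene-6-(triisopropylsilyloxy)-1,2,3,4-tetrahydronaphthalen-1-ol F1 as carbinol epimers. Reduction of the exocyclic alkene with H2 and RhCl(PPh3)3, or with diimide, should occur from the face away from the C1 aryl group. That leaves the methyl group cis to the aryl group in (3R,4S)-4-[3,5-dimethoxy-4-(triisopropylsilyloxy)phenyl]-5,7-dimethoxy-3-methyl-6-(triisopropylsilyloxy)-1,2,3,4-tetrahydronaphthalen-1-ol F2. Oxidation with Dess–Martin periodinane comes back to the route at 15. The alkene is reduced before the oxidation so that no 4H-naphthalenone able to tautomerise to a naphthol is passed.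

**Step 5.**
- What may go wrong: the neighbouring dioxolane may capture the benzhydryl cation or be opened, water may add back, and the quinone methide may oligomerise on concentration.
- Fallback: it sets out from 7. 4-Methylbenzenesulfinic acid in CH2Cl2 over 4 Å MS converts 7 into the storable sulfone 4-{[6-(1,3-dioxolan-2-yl)-2,4-dimethoxy-3-(triisopropylsilyloxy)phenyl](4-methylbenzenesulfonyl)methyl}-2,6-dimethoxyphenol F3. Under the conditions of step 6 with one added equivalent of NaOt-Bu, its phenolate expels sulfinate, and the quinone methide is borylated as it forms. The sequence comes back to the route at 10.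

**Step 6.**
- What may go wrong: face selection may be poor and addition slow because the methide carbon carries a di-ortho-substituted aryl group. The electron-rich dibenzylic boronate may undergo protodeboronation before it is silylated.
- Fallback: it sets out from 8. Borylation with CuCl and an achiral bisphosphine, followed by the same silylation, gives racemic 2-{[6-(1,3-dioxolan-2-yl)-2,4-dimethoxy-3-(triisopropylsilyloxy)phenyl][3,5-dimethoxy-4-(triisopropylsilyloxy)phenyl]methyl}-4,4,5,5-tetramethyl-1,3,2-dioxaborolane F4. The enantiomers are separated by preparative chromatography on a chiral stationary phase, and the S enantiomer comes back to the route at 10.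

**Step 7.**
- What may go wrong: the boronate complex may form incompletely at the crowded boron atom, methoxide may cleave an aryl silyl ether, and iodine may attack the electron-rich rings.
- Fallback: it sets out from 8 and avoids boron altogether.
  - CH2=C(CH3)MgBr adds 1,6 to the quinone methide without a catalyst in THF at –78 °C and gives racemic 4-{1-[6-(1,3-dioxolan-2-yl)-2,4-dimethoxy-3-(triisopropylsilyloxy)phenyl]-2-methylprop-2-en-1-yl}-2,6-dimethoxyphenol F5.
  - Acylation with (1S)-camphanic chloride gives two diastereomeric esters. The one with S configuration at C1, 4-{(1S)-1-[6-(1,3-dioxolan-2-yl)-2,4-dimethoxy-3-(triisopropylsilyloxy)phenyl]-2-methylprop-2-en-1-yl}-2,6-dimethoxyphenyl (1S,4R)-4,7,7-trimethyl-3-oxo-2-oxabicyclo[2.2.1]heptane-1-carboxylate F6, is separated by crystallisation or chromatography.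
  - K2CO3 in MeOH releases 4-{(1S)-1-[6-(1,3-dioxolan-2-yl)-2,4-dimethoxy-3-(triisopropylsilyloxy)phenyl]-2-methylprop-2-en-1-yl}-2,6-dimethoxyphenol F7.
  - Silylation with i-Pr3SiCl and imidazole comes back to the route at 13.

**Step 12.**
- What may go wrong: a palladium hydride may shift the new double bond or dehydrogenate ring B to the naphthalene, and oxidative addition into the tetrasubstituted enol triflate may be slow.
- Fallback: it sets out from 17 and also replaces step 11. NaBH4 in MeOH/THF gives (3S,4S)-4-[3,5-dimethoxy-4-(triisopropylsilyloxy)phenyl]-5,7-dimethoxy-2,3-dimethyl-6-(triisopropylsilyloxy)-1,2,3,4-tetrahydronaphthalen-1-ol F8 as a mixture of epimers. Catalytic TsOH in toluene at 50 °C ionises the C4 alcohol, and the cation can lose a proton only from C3, so all epimers converge. The sequence comes back to the route at 20.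

## Further compounds

F1 | step 9 | (4S)-4-[3,5-dimethoxy-4-(triisopropylsilyloxy)phenyl]-5,7-dimethoxy-3-methylidene-6-(triisopropylsilyloxy)-1,2,3,4-tetrahydronaphthalen-1-ol (C1 epimers) | COc1cc([C@H]2c3c(cc(OC)c(O[Si](C(C)C)(C(C)C)C(C)C)c3OC)C(O)CC2=C)cc(OC)c1O[Si](C(C)C)(C(C)C)C(C)C
F2 | step 9 | (3R,4S)-4-[3,5-dimethoxy-4-(triisopropylsilyloxy)phenyl]-5,7-dimethoxy-3-methyl-6-(triisopropylsilyloxy)-1,2,3,4-tetrahydronaphthalen-1-ol (C1 epimers) | COc1cc([C@H]2c3c(cc(OC)c(O[Si](C(C)C)(C(C)C)C(C)C)c3OC)C(O)C[C@H]2C)cc(OC)c1O[Si](C(C)C)(C(C)C)C(C)C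
F3 | step 5 | racemic 4-{[6-(1,3-dioxolan-2-yl)-2,4-dimethoxy-3-(triisopropylsilyloxy)phenyl](4-methylbenzenesulfonyl)methyl}-2,6-dimethoxyphenol | COc1cc(cc(OC)c1O)C(c1c(C2OCCO2)cc(OC)c(O[Si](C(C)C)(C(C)C)C(C)C)c1OC)S(=O)(=O)c1ccc(C)cc1
F4 | step 6 | racemic 2-{[6-(1,3-dioxolan-2-yl)-2,4-dimethoxy-3-(triisopropylsilyloxy)phenyl][3,5-dimethoxy-4-(triisopropylsilyloxy)phenyl]methyl}-4,4,5,5-tetramethyl-1,3,2-dioxaborolane | COc1cc(cc(OC)c1O[Si](C(C)C)(C(C)C)C(C)C)C(c1c(C2OCCO2)cc(OC)c(O[Si](C(C)C)(C(C)C)C(C)C)c1OC)B1OC(C)(C)C(C)(C)O1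
F5 | step 7 | racemic 4-{1-[6-(1,3-dioxolan-2-yl)-2,4-dimethoxy-3-(triisopropylsilyloxy)phenyl]-2-methylprop-2-en-1-yl}-2,6-dimethoxyphenol | COc1cc(cc(OC)c1O)C(c1c(C2OCCO2)cc(OC)c(O[Si](C(C)C)(C(C)C)C(C)C)c1OC)C(C)=C
F6 | step 7 | 4-{(1S)-1-[6-(1,3-dioxolan-2-yl)-2,4-dimethoxy-3-(triisopropylsilyloxy)phenyl]-2-methylprop-2-en-1-yl}-2,6-dimethoxyphenyl (1S,4R)-4,7,7-trimethyl-3-oxo-2-oxabicyclo[2.2.1]heptane-1-carboxylate | COc1cc(cc(OC)c1OC(=O)[C@@]12CC[C@@](C)(C(=O)O1)C2(C)C)[C@@H](c1c(C2OCCO2)cc(OC)c(O[Si](C(C)C)(C(C)C)C(C)C)c1OC)C(C)=C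
F7 | step 7 | 4-{(1S)-1-[6-(1,3-dioxolan-2-yl)-2,4-dimethoxy-3-(triisopropylsilyloxy)phenyl]-2-methylprop-2-en-1-yl}-2,6-dimethoxyphenol | COc1cc(cc(OC)c1O)[C@@H](c1c(C2OCCO2)cc(OC)c(O[Si](C(C)C)(C(C)C)C(C)C)c1OC)C(C)=C
F8 | step 12 | (3S,4S)-4-[3,5-dimethoxy-4-(triisopropylsilyloxy)phenyl]-5,7-dimethoxy-2,3-dimethyl-6-(triisopropylsilyloxy)-1,2,3,4-tetrahydronaphthalen-1-ol (C1 and C2 epimers) | COc1cc([C@H]2c3c(cc(OC)c(O[Si](C(C)C)(C(C)C)C(C)C)c3OC)C(O)C(C)[C@H]2C)cc(OC)c1O[Si](C(C)C)(C(C)C)C(C)C
A1 | alternative 1 | (Z)-2-{2-[4-(tert-butyldimethylsilyloxy)-3,5-dimethoxyphenyl]ethenyl}-4,4,5,5-tetramethyl-1,3,2-dioxaborolane | COc1cc(/C=C\B2OC(C)(C)C(C)(C)O2)cc(OC)c1O[Si](C)(C)C(C)(C)C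
A2 | alternative 1 | 3-(tert-butyldimethylsilyloxy)-6-(dimethoxymethyl)-2,4-dimethoxyphenyl trifluoromethanesulfonate | COC(OC)c1cc(OC)c(O[Si](C)(C)C(C)(C)C)c(OC)c1OS(=O)(=O)C(F)(F)F
A3 | alternative 1 | 2-{(1S,2S)-1-[4-(tert-butyldimethylsilyloxy)-3,5-dimethoxyphenyl]-1-[3-(tert-butyldimethylsilyloxy)-6-(dimethoxymethyl)-2,4-dimethoxyphenyl]propan-2-yl}-4,4,5,5-tetramethyl-1,3,2-dioxaborolane | COc1cc(cc(OC)c1O[Si](C)(C)C(C)(C)C)[C@@H](c1c(C(OC)OC)cc(OC)c(O[Si](C)(C)C(C)(C)C)c1OC)[C@H](C)B1OC(C)(C)C(C)(C)O1
A4 | alternative 2 | 4-{[2,4-dimethoxy-6-[(2E)-2-methylbut-2-en-1-yl]-3-(triisopropylsilyloxy)phenyl]methylidene}-2,6-dimethoxycyclohexa-2,5-dien-1-one | COC1=CC(=Cc2c(C/C(C)=C/C)cc(OC)c(O[Si](C(C)C)(C(C)C)C(C)C)c2OC)C=C(OC)C1=O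
A5 | alternative 2 | 4-[(1S,2S)-6,8-dimethoxy-2,3-dimethyl-7-(triisopropylsilyloxy)-1,2-dihydronaphthalen-1-yl]-2,6-dimethoxyphenol | COc1cc(cc(OC)c1O)[C@H]1c2c(OC)c(O[Si](C(C)C)(C(C)C)C(C)C)c(OC)cc2C=C(C)[C@H]1C
A6 | alternative 3 | (1S,2R)-1-[4-(tert-butyldimethylsilyloxy)-3,5-dimethoxyphenyl]-1-[3-(tert-butyldimethylsilyloxy)-2,4-dimethoxy-6-propanoylphenyl]propan-2-yl 4-methylbenzenesulfonate | CCC(=O)c1cc(OC)c(O[Si](C)(C)C(C)(C)C)c(OC)c1[C@H](c1cc(OC)c(O[Si](C)(C)C(C)(C)C)c(OC)c1)[C@@H](C)OS(=O)(=O)c1ccc(C)cc1
A7 | alternative 3 | (2R,3S,4S)-6-(tert-butyldimethylsilyloxy)-4-[4-(tert-butyldimethylsilyloxy)-3,5-dimethoxyphenyl]-5,7-dimethoxy-2,3-dimethyl-3,4-dihydronaphthalen-1(2H)-one | COc1cc(cc(OC)c1O[Si](C)(C)C(C)(C)C)[C@H]1c2c(OC)c(O[Si](C)(C)C(C)(C)C)c(OC)cc2C(=O)[C@H](C)[C@H]1C
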